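The whole plan rests on cutting ring A at C4–C5 and C1–C6. The feature exploited is the semicyclic diene C16=C1–C2=C3 of ring A, an exocyclic methylene on C1 conjugated with the alkene at the ring-fusion carbon C3: a vinylallene that reacts as a diene through C4=C3–C2=C1 keeps its other allene bond, C1=C16, and so delivers this array directly. One thermal Diels–Alder reaction with 1,1-bis(phenylsulfonyl)ethene as ethylene equivalent thus closes ring A, installs both double bonds and sets C4. Its precursor is a ring B 1-allenylcyclohexene already carrying the C7 methyl, the C8 silyl ether, C10, C11 and the C13 methyl ester, made from a quinone monoketal.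

Key step: step 10

Locants: ring A is C1 (bearing exocyclic C16), C2, C3, C4, C5, C6; ring B is C3, C4, C7 (methyl), C8 (oxygen), C9, C10 (side chain); the side chain is C11 (methyl), C12 (oxygen), C13 (carbonyl), C14, C15. The target is 4S,7S,8R,10S,11S,12R: C4–C5 and the C10 side chain lie on one face of ring B, the C7 methyl and C8 oxygen on the other.

Assumption 1: the (R,S,S)-phosphoramidite is taken as the ligand antipode that gives the 5S enone 2, by analogy with the face this ligand family selects in cyclohex-2-enone.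

Assumption 2: (+)-(camphorsulfonyl)oxaziridine is taken as the reagent antipode that reinforces the substrate-directed facial preference in step 12.

Step 1
Reactants: 1 4,4-dimethoxycyclohexa-2,5-dien-1-one
Product: 2 (5S)-4,4-dimethoxy-5-methylcyclohex-2-en-1-one
Conditions: Me2Zn (1.5 equiv), Cu(OTf)2 (2 mol %), (R,S,S)-O,O'-(1,1'-binaphthalene-2,2'-diyl) N,N-bis(1-phenylethyl)phosphoramidite (4 mol %), toluene, −25 °C; aq NH4Cl
Reagents that add atoms: dimethylzinc, C[Zn]C
Why: Copper-catalysed asymmetric conjugate addition of a dialkylzinc to a prochiral cross-conjugated dienone, in which the chiral copper–phosphoramidite complex chooses between the two enantiotopic faces of a C=C bond and delivers methyl to one β-carbon, setting the 5S centre (C7 of the target) next to the ketal carbon (the later C8).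

Step 2
Reactants: 2 (5S)-4,4-dimethoxy-5-methylcyclohex-2-en-1-one
Product: 4 (5S)-4,4-dimethoxy-5-methylcyclohex-1-en-1-yl acetate, via lithium enolate 3 (not isolated)
Conditions: LiBH(s-Bu)3 (1.05 equiv), THF, −78 °C; then Ac2O, −78 to 0 °C
Reagents that add atoms: acetic anhydride, CC(=O)OC(C)=O
Why: Conjugate hydride reduction of the β-unsubstituted enone by the bulky trialkylborohydride gives enolate 3 with its double bond fixed between C3 and C10, and O-acetylation stores this regiochemistry as an enol ester that survives the next three steps, no stereocentre being formed.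

Step 3
Reactants: 4 (5S)-4,4-dimethoxy-5-methylcyclohex-1-en-1-yl acetate
Product: 5 (5S)-5-methyl-4-oxocyclohex-1-en-1-yl acetate
Conditions: pyridinium p-toluenesulfonate (10 mol %), acetone–H2O, rt
Reagents that add atoms: water, O
Why: Acid-catalysed hydrolysis of the dimethyl ketal, which is much faster than hydrolysis of the enol acetate or enolisation of the liberated ketone towards C7 under these buffered conditions, unmasks the C8 carbonyl.

Step 4
Reactants: 5 (5S)-5-methyl-4-oxocyclohex-1-en-1-yl acetate
Product: 6 (4R,5S)-4-hydroxy-5-methylcyclohex-1-en-1-yl acetate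
Conditions: LiBH(s-Bu)3 (1.05 equiv), THF, −78 °C; aq NH4Cl
Reagents that add atoms: none
Why: Diastereoselective ketone reduction with a bulky trialkylborohydride, in which hydride attacks the C8 carbonyl from the face opposite the neighbouring C7 methyl and so gives the alcohol cis to that methyl (8R), the enol ester being untouched at low temperature.

Step 5
Reactants: 6 (4R,5S)-4-hydroxy-5-methylcyclohex-1-en-1-yl acetate
Product: 7 (4R,5S)-4-[tert-butyl(dimethyl)silyl]oxy-5-methylcyclohex-1-en-1-yl acetate
Conditions: TBSOTf, 2,6-lutidine, CH2Cl2, −78 to 0 °C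
Reagents that add atoms: tert-butyldimethylsilyl trifluoromethanesulfonate, CC(C)(C)[Si](C)(C)OS(=O)(=O)C(F)(F)F
Why: Silylation of a hindered secondary alcohol with a silyl triflate and a non-nucleophilic pyridine base, conditions under which the enol acetate is inert.

Step 6
Reactants: 7 (4R,5S)-4-[tert-butyl(dimethyl)silyl]oxy-5-methylcyclohex-1-en-1-yl acetate, 8 methyl (2E)-but-2-enoate
Product: 10 methyl (3R)-3-[(1S,4S,5R)-5-[tert-butyl(dimethyl)silyl]oxy-4-methyl-2-oxocyclohexyl]butanoate, via lithium enolate 9 (not isolated)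
Conditions: MeLi (2.0 equiv), THF, 0 °C; then 8 (1.2 equiv), −78 to −20 °C; aq NH4Cl
Reagents that add atoms: none
Why: Cleavage of the enol acetate with two equivalents of MeLi releases the regiodefined lithium enolate 9, whose Michael addition to the (E)-enoate through a lithium-chelated closed transition state should occur on the ring face opposite the axial C8 silyloxy group (side chain trans to the C7 methyl and C8 oxygen, which is also the equatorial thermodynamic position at C10) with the syn topicity expected for a cyclic E-enolate, and this fixes C11.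

Step 7
Reactants: 10 methyl (3R)-3-[(1S,4S,5R)-5-[tert-butyl(dimethyl)silyl]oxy-4-methyl-2-oxocyclohexyl]butanoate
Product: 12 methyl (3R)-3-[(1S,4S,5R)-5-[tert-butyl(dimethyl)silyl]oxy-4-methyl-2-(trifluoromethylsulfonyloxy)cyclohex-2-en-1-yl]butanoate, via lithium enolate 11 (not isolated)
Conditions: LiN(iPr)2 (1.05 equiv), THF, −78 °C; then PhNTf2, −78 to 0 °C; aq NH4Cl
Reagents that add atoms: N-phenylbis(trifluoromethanesulfonimide), O=S(=O)(N(c1ccccc1)S(=O)(=O)C(F)(F)F)C(F)(F)F
Why: Kinetic deprotonation takes the less substituted α-carbon C4 (a CH2) in preference to the tertiary C10–H and to the ester, and O-sulfonylation of enolate 11 gives the C3=C4 alkenyl triflate without touching C7 or C10.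

Step 8
Reactants: 12 alkenyl triflate (C3–OTf, C3=C4), 13 prop-2-yn-1-ol
Product: 14 methyl (3R)-3-[(1S,4S,5R)-5-[tert-butyl(dimethyl)silyl]oxy-2-(3-hydroxyprop-1-yn-1-yl)-4-methylcyclohex-2-en-1-yl]butanoate
Conditions: Pd(PPh3)4 (5 mol %), CuI (10 mol %), Et3N, THF, rt
Reagents that add atoms: none
Why: Sonogashira coupling of an alkenyl triflate with a terminal alkyne, which tolerates the free hydroxyl, the ester and the silyl ether and joins C3 to C2.

Step 9
Reactants: 14 enynol (C3–C2≡C1–C16H2OH)
Product: 17 methyl (3R)-3-[(1S,4S,5R)-5-[tert-butyl(dimethyl)silyl]oxy-4-methyl-2-(propa-1,2-dien-1-yl)cyclohex-2-en-1-yl]butanoate, via sulfonylhydrazine 15 (not isolated), via propargylic diazene 16 (not isolated)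
Conditions: PPh3, DEAD, THF, −15 °C; then 2-nitrobenzenesulfonylhydrazide, −15 °C to rt
Reagents that add atoms: none
Why: Myers allene synthesis, in which Mitsunobu displacement of the primary propargylic alcohol gives 15, loss of 2-nitrobenzenesulfinic acid on warming gives diazene 16, and sigmatropic loss of N2 moves hydrogen to C2 and turns the alkyne into the terminal allene C2=C1=C16 conjugated with C3=C4.

Step 10
Reactants: 17 ring B vinylallene (C8 silyl ether, C13 methyl ester), 18 1,1-bis(phenylsulfonyl)ethene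
Product: 19 methyl (3R)-3-[(1S,3R,4S,4aS)-3-[tert-butyl(dimethyl)silyl]oxy-4-methyl-7-methylidene-5,5-bis(phenylsulfonyl)-1,2,3,4,4a,5,6,7-octahydronaphthalen-1-yl]butanoate
Conditions: 18 (1.3 equiv), BHT (cat.), toluene, 25 to 50 °C, dark
Reagents that add atoms: none
Why: The s-cis diene C4=C3–C2=C1 of vinylallene 17 and the electron-poor alkene 18 combine in a thermal, concerted but asynchronous [4+2] cycloaddition that is helped by rehybridisation of the sp carbon C1, the closest known reaction types being the Diels–Alder reactions of vinylallenes with activated dienophiles and of 18 with 1,3-dienes as an ethylene equivalent. Ring A closes by intermolecular six-membered annulation onto ring B, C4–C5 and C1–C6 being formed in the same step, and the allene bond C1=C16 that takes no part is left as the exocyclic methylene conjugated with the new C2=C3 bond. The only new stereocentre, C4, is set by ring B: the dienophile should reach C4 from the face opposite the adjacent C7 methyl and the C8 silyloxy group (pseudoaxial methyl in one half-chair, axial silyloxy in the other), so that C4–C5 forms trans to the C7 methyl, while the C10 side chain on the attacked face is 1,3 to C4 and far from C1 and should lower but not reverse this preference. Because 18 carries no stereochemistry, endo/exo selectivity plays no part, and the ring alkene holds C7 trans to the allenyl group, so that no [1,5]-hydrogen shift can compete. As to orientation, the unsubstituted CH2 terminus is expected to bond to C1, which is flanked above and below the diene plane by the allenic hydrogens, and the bis-sulfonyl carbon to C4, which makes the C5 sulfones homoallylic and cleanly removable. The high reactivity of 18 allows reaction near room temperature, which keeps dimerisation of the allene slow.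

Step 11
Reactants: 19 C5 bis-sulfonyl octalin with the exocyclic diene
Product: 21 methyl (3R)-3-[(1S,3R,4S,4aS)-3-[tert-butyl(dimethyl)silyl]oxy-4-methyl-7-methylidene-1,2,3,4,4a,5,6,7-octahydronaphthalen-1-yl]butanoate, via monosulfone 20 (not isolated)
Conditions: Mg turnings (excess), MeOH, rt to 50 °C
Reagents that add atoms: none
Why: Reductive desulfonylation by electron transfer from magnesium in methanol cleaves the two C5–S bonds one after the other, each carbanion being protonated by the solvent, and because the sulfones are homoallylic and not conjugated with the diene, the double bonds, the methyl ester, the silyl ether and all stereocentres should be unaffected.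

Step 12
Reactants: 21 diene ester (C12 H2, C13 CO2Me)
Product: 23 methyl (2R,3S)-2-hydroxy-3-[(1S,3R,4S,4aS)-3-[tert-butyl(dimethyl)silyl]oxy-4-methyl-7-methylidene-1,2,3,4,4a,5,6,7-octahydronaphthalen-1-yl]butanoate, via potassium enolate 22 (not isolated)
Conditions: KN(SiMe3)2 (1.2 equiv), THF, −78 °C; then (+)-(camphorsulfonyl)oxaziridine, −78 °C; aq NH4Cl
Reagents that add atoms: (+)-(camphorsulfonyl)oxaziridine, CC1(C)[C@@H]2CC[C@]13CS(=O)(=O)N4O[C@@]34C2
Why: Enolate hydroxylation with an N-sulfonyloxaziridine (Davis oxidation), in which the C11–H bond lies in the enolate plane to avoid allylic strain and oxygen is transferred to C12 on the face away from the bulky ring carbon C10, giving the 12R alcohol, the camphor-derived reagent being chosen to reinforce this 1,2-induction.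

Step 13
Reactants: 23 α-hydroxy ester (12R)
Product: 24 (2R,3S)-2-hydroxy-N-methoxy-N-methyl-3-[(1S,3R,4S,4aS)-3-[tert-butyl(dimethyl)silyl]oxy-4-methyl-7-methylidene-1,2,3,4,4a,5,6,7-octahydronaphthalen-1-yl]butanamide
Conditions: MeNH(OMe)·HCl (1.5 equiv), iPrMgCl (4 equiv), THF, −20 to 0 °C
Reagents that add atoms: N,O-dimethylhydroxylamine hydrochloride, CNOC.Cl
Why: Aminolysis of the methyl ester by the chloromagnesium amide of N,O-dimethylhydroxylamine (Weinreb amide formation), in which the C12 hydroxyl is carried as its magnesium alkoxide and the α-centre is not enolised at low temperature.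

Step 14
Reactants: 24 α-hydroxy Weinreb amide, 25 (2-methylprop-1-en-1-yl)magnesium bromide
Product: 26 (2S,3R)-3-hydroxy-6-methyl-2-[(1S,3R,4S,4aS)-3-[tert-butyl(dimethyl)silyl]oxy-4-methyl-7-methylidene-1,2,3,4,4a,5,6,7-octahydronaphthalen-1-yl]hept-5-en-4-one
Conditions: 25 (3.5 equiv), THF, 0 °C; aq NH4Cl
Reagents that add atoms: none
Why: Weinreb ketone synthesis, in which the first equivalent of the alkenyl Grignard reagent deprotonates the C12 hydroxyl and a second adds to the amide to give a chelated tetrahedral adduct that cannot add again and collapses to the C13 enone only on work-up.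

Step 15
Reactants: 26 silyl-protected α-hydroxy enone
Product: 27 (2S,3R)-3-hydroxy-2-[(1S,3R,4S,4aS)-3-hydroxy-4-methyl-7-methylidene-1,2,3,4,4a,5,6,7-octahydronaphthalen-1-yl]-6-methylhept-5-en-4-one
Conditions: HF·pyridine, pyridine, THF, 0 °C to rt
Reagents that add atoms: none
Why: Fluoride-induced cleavage of the secondary silyl ether under buffered conditions that should spare the exocyclic diene, the enone and the α-ketol.

Step 16
Reactants: 27 C8,C12-diol
Product: 28 target diacetate CNP0302999.1
Conditions: Ac2O, pyridine, DMAP (cat.), CH2Cl2, 0 °C to rt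
Reagents that add atoms: acetic anhydride, CC(=O)OC(C)=O
Why: Nucleophile-catalysed acylation of both secondary alcohols (C8 and C12) with acetic anhydride, which needs no strong base and so should leave the C12 centre next to the ketone, the diene and the enone intact.

Compound list

1 | 4,4-dimethoxycyclohexa-2,5-dien-1-one | COC1(OC)C=CC(=O)C=C1 | starting material
2 | (5S)-4,4-dimethoxy-5-methylcyclohex-2-en-1-one | O=C1C[C@H](C)C(OC)(OC)C=C1 | intermediate
3 | lithium (5S)-4,4-dimethoxy-5-methylcyclohex-1-en-1-olate | [Li]OC1=CCC(OC)(OC)[C@@H](C)C1 | intermediate (not isolated)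
4 | (5S)-4,4-dimethoxy-5-methylcyclohex-1-en-1-yl acetate | CC(=O)OC1=CCC(OC)(OC)[C@@H](C)C1 | intermediate
5 | (5S)-5-methyl-4-oxocyclohex-1-en-1-yl acetate | CC(=O)OC1=CCC(=O)[C@@H](C)C1 | intermediate
6 | (4R,5S)-4-hydroxy-5-methylcyclohex-1-en-1-yl acetate | CC(=O)OC1=CC[C@@H](O)[C@@H](C)C1 | intermediate
7 | (4R,5S)-4-[tert-butyl(dimethyl)silyl]oxy-5-methylcyclohex-1-en-1-yl acetate | CC(=O)OC1=CC[C@@H](O[Si](C)(C)C(C)(C)C)[C@@H](C)C1 | intermediate
8 | methyl (2E)-but-2-enoate | C/C=C/C(=O)OC | starting material
9 | lithium (4R,5S)-4-[tert-butyl(dimethyl)silyl]oxy-5-methylcyclohex-1-en-1-olate | [Li]OC1=CC[C@@H](O[Si](C)(C)C(C)(C)C)[C@@H](C)C1 | intermediate (not isolated)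
10 | methyl (3R)-3-[(1S,4S,5R)-5-[tert-butyl(dimethyl)silyl]oxy-4-methyl-2-oxocyclohexyl]butanoate (ring B keto ester) | O=C1C[C@H](C)[C@H](O[Si](C)(C)C(C)(C)C)C[C@H]1[C@H](C)CC(=O)OC | intermediate
11 | lithium enolate of 10 with the double bond C3=C4 | [Li]OC1=C[C@H](C)[C@H](O[Si](C)(C)C(C)(C)C)C[C@H]1[C@H](C)CC(=O)OC | intermediate (not isolated)
12 | methyl (3R)-3-[(1S,4S,5R)-5-[tert-butyl(dimethyl)silyl]oxy-4-methyl-2-(trifluoromethylsulfonyloxy)cyclohex-2-en-1-yl]butanoate | FC(F)(F)S(=O)(=O)OC1=C[C@H](C)[C@H](O[Si](C)(C)C(C)(C)C)C[C@H]1[C@H](C)CC(=O)OC | intermediate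
13 | prop-2-yn-1-ol | C#CCO | starting material
14 | methyl (3R)-3-[(1S,4S,5R)-5-[tert-butyl(dimethyl)silyl]oxy-2-(3-hydroxyprop-1-yn-1-yl)-4-methylcyclohex-2-en-1-yl]butanoate | OCC#CC1=C[C@H](C)[C@H](O[Si](C)(C)C(C)(C)C)C[C@H]1[C@H](C)CC(=O)OC | intermediate
15 | N-alkyl-N-(2-nitrophenylsulfonyl)hydrazine from 14 (C16H2–N(NH2)SO2Ar in place of C16H2OH) | NN(CC#CC1=C[C@H](C)[C@H](O[Si](C)(C)C(C)(C)C)C[C@H]1[C@H](C)CC(=O)OC)S(=O)(=O)c1ccccc1[N+](=O)[O-] | intermediate (not isolated)
16 | propargylic monoalkyl diazene from 15 (C16H2–N=NH) | N=NCC#CC1=C[C@H](C)[C@H](O[Si](C)(C)C(C)(C)C)C[C@H]1[C@H](C)CC(=O)OC | intermediate (not isolated)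
17 | methyl (3R)-3-[(1S,4S,5R)-5-[tert-butyl(dimethyl)silyl]oxy-4-methyl-2-(propa-1,2-dien-1-yl)cyclohex-2-en-1-yl]butanoate (ring B vinylallene) | C=C=CC1=C[C@H](C)[C@H](O[Si](C)(C)C(C)(C)C)C[C@H]1[C@H](C)CC(=O)OC | intermediate
18 | 1,1-bis(phenylsulfonyl)ethene | C=C(S(=O)(=O)c1ccccc1)S(=O)(=O)c1ccccc1 | starting material
19 | methyl (3R)-3-[(1S,3R,4S,4aS)-3-[tert-butyl(dimethyl)silyl]oxy-4-methyl-7-methylidene-5,5-bis(phenylsulfonyl)-1,2,3,4,4a,5,6,7-octahydronaphthalen-1-yl]butanoate (C5 bis-sulfonyl octalin) | C=C1C=C2[C@@H](C(S(=O)(=O)c3ccccc3)(S(=O)(=O)c3ccccc3)C1)[C@H](C)[C@H](O[Si](C)(C)C(C)(C)C)C[C@H]2[C@H](C)CC(=O)OC | intermediate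
20 | C5 monosulfone of 19 (either configuration at C5) | C=C1C=C2[C@@H](C(S(=O)(=O)c3ccccc3)C1)[C@H](C)[C@H](O[Si](C)(C)C(C)(C)C)C[C@H]2[C@H](C)CC(=O)OC | intermediate (not isolated)
21 | methyl (3R)-3-[(1S,3R,4S,4aS)-3-[tert-butyl(dimethyl)silyl]oxy-4-methyl-7-methylidene-1,2,3,4,4a,5,6,7-octahydronaphthalen-1-yl]butanoate | C=C1C=C2[C@@H](CC1)[C@H](C)[C@H](O[Si](C)(C)C(C)(C)C)C[C@H]2[C@H](C)CC(=O)OC | intermediate
22 | potassium ester enolate of 21 (C12=C13, enolate geometry not specified) | C=C1C=C2[C@@H](CC1)[C@H](C)[C@H](O[Si](C)(C)C(C)(C)C)C[C@H]2[C@H](C)C=C(O[K])OC | intermediate (not isolated)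
23 | methyl (2R,3S)-2-hydroxy-3-[(1S,3R,4S,4aS)-3-[tert-butyl(dimethyl)silyl]oxy-4-methyl-7-methylidene-1,2,3,4,4a,5,6,7-octahydronaphthalen-1-yl]butanoate | C=C1C=C2[C@@H](CC1)[C@H](C)[C@H](O[Si](C)(C)C(C)(C)C)C[C@H]2[C@H](C)[C@@H](O)C(=O)OC | intermediate
24 | (2R,3S)-2-hydroxy-N-methoxy-N-methyl-3-[(1S,3R,4S,4aS)-3-[tert-butyl(dimethyl)silyl]oxy-4-methyl-7-methylidene-1,2,3,4,4a,5,6,7-octahydronaphthalen-1-yl]butanamide | C=C1C=C2[C@@H](CC1)[C@H](C)[C@H](O[Si](C)(C)C(C)(C)C)C[C@H]2[C@H](C)[C@@H](O)C(=O)N(C)OC | intermediate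
25 | (2-methylprop-1-en-1-yl)magnesium bromide, Me2C=CHMgBr | CC(C)=C[Mg]Br | starting material
26 | (2S,3R)-3-hydroxy-6-methyl-2-[(1S,3R,4S,4aS)-3-[tert-butyl(dimethyl)silyl]oxy-4-methyl-7-methylidene-1,2,3,4,4a,5,6,7-octahydronaphthalen-1-yl]hept-5-en-4-one | C=C1C=C2[C@@H](CC1)[C@H](C)[C@H](O[Si](C)(C)C(C)(C)C)C[C@H]2[C@H](C)[C@@H](O)C(=O)C=C(C)C | intermediate
27 | (2S,3R)-3-hydroxy-2-[(1S,3R,4S,4aS)-3-hydroxy-4-methyl-7-methylidene-1,2,3,4,4a,5,6,7-octahydronaphthalen-1-yl]-6-methylhept-5-en-4-one | C=C1C=C2[C@@H](CC1)[C@H](C)[C@H](O)C[C@H]2[C@H](C)[C@@H](O)C(=O)C=C(C)C | intermediate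
28 | (2S,3R)-2-[(1S,3R,4S,4aS)-3-acetoxy-4-methyl-7-methylidene-1,2,3,4,4a,5,6,7-octahydronaphthalen-1-yl]-6-methyl-4-oxohept-5-en-3-yl acetate (CNP0302999.1) | C=C1C=C2[C@@H](CC1)[C@H](C)[C@H](OC(C)=O)C[C@H]2[C@H](C)[C@@H](OC(C)=O)C(=O)C=C(C)C | target

Total step count: 16. Longest linear sequence: 16 steps (1 to 28).

Steps most likely to fail

Step 10 (cycloaddition). Facial discrimination at C4 may be low if the C10 side chain crowds the attacked face. Bonding may also occur in the opposite orientation, which would leave allylic sulfonyl groups at C6 whose reductive removal can shift the C1=C16 double bond. The allene may be lost by dimerisation or ene reaction before it cycloadds. The fallback sets out from keto ester 10 and comes back at diene ester 21, by Robinson annulation and Wittig methylenation. The kinetic enolate 11 (LiN(iPr)2, THF, −78 °C) is added to 3-(trimethylsilyl)but-3-en-2-one to give silyl diketone F1, the new C4–C5 bond forming anti to the C7 methyl. NaOMe in MeOH removes the silyl group to give 1,5-diketone F2 and closes ring A by aldol condensation between C2 and C3 to bicyclic enone F3 (C1 ketone, C2=C3). Methylenation of the C1 ketone with Ph3P=CH2 (Ph3PCH3Br, KOtBu, THF, 0 °C) gives 21, and the route continues with step 12.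

Step 6 (Michael addition). Addition of the ketone enolate to the β-substituted enoate may be slow, with competing proton transfer. The C10/C11 relationship may be poorly controlled if the closed transition state does not dominate. The fallback sets out from enol acetate 7 and comes back at keto ester 10, by an amine-catalysed Mukaiyama–Michael addition in which the catalyst, not the enolate face, fixes C11. MeLi and then Me3SiCl convert 7 into trimethylsilyl enol ether F4. This adds to (E)-but-2-enal in the presence of (2S,5S)-5-benzyl-2-tert-butyl-3-methylimidazolidin-4-one trifluoroacetate (iminium activation; catalyst antipode assigned by analogy with other π-nucleophiles) to give keto aldehyde F5, with C10 settling in the equatorial position. Pinnick oxidation (NaClO2, NaH2PO4, 2-methylbut-2-ene, t-BuOH–H2O) gives keto acid F6, and Me3SiCHN2 in MeOH–toluene gives 10.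

Step 12 (hydroxylation). Facial control at C12 from the single neighbouring centre C11 may be incomplete, and the electron-rich diene may be partly oxidised. The fallback sets out from ester 21 and comes back at Weinreb amide 24, with C12 set by a covalently bound auxiliary. LiOH in THF–H2O gives carboxylic acid F7. Activation with pivaloyl chloride and Et3N, then the lithium salt of (R)-4-benzyl-1,3-oxazolidin-2-one, gives imide F8. NaN(SiMe3)2 followed by 2-(phenylsulfonyl)-3-phenyloxaziridine hydroxylates the chelated Z-enolate on the face away from the benzyl group to give hydroxy imide F9 (12R). AlMe3 with MeNH(OMe)·HCl displaces the auxiliary and gives 24.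

Further compounds

F1 | step 10 | silyl diketone, the C4-[3-oxo-2-(trimethylsilyl)butyl] derivative of 10 (C4 substituent trans to C7 methyl, silyl-bearing carbon as a mixture) | O=C1[C@@H](CC([Si](C)(C)C)C(C)=O)[C@H](C)[C@H](O[Si](C)(C)C(C)(C)C)C[C@H]1[C@H](C)CC(=O)OC
F2 | step 10 | 1,5-diketone, the C4-(3-oxobutyl) derivative of 10 | O=C1[C@@H](CCC(C)=O)[C@H](C)[C@H](O[Si](C)(C)C(C)(C)C)C[C@H]1[C@H](C)CC(=O)OC
F3 | step 10 | bicyclic enone, the C1 ketone analogue of 21 (C1=O in place of C1=C16) | O=C1C=C2[C@@H](CC1)[C@H](C)[C@H](O[Si](C)(C)C(C)(C)C)C[C@H]2[C@H](C)CC(=O)OC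
F4 | step 6 | trimethylsilyl enol ether, (4R,5S)-4-[tert-butyl(dimethyl)silyl]oxy-5-methyl-1-(trimethylsilyloxy)cyclohex-1-ene | C[Si](C)(C)OC1=CC[C@@H](O[Si](C)(C)C(C)(C)C)[C@@H](C)C1
F5 | step 6 | keto aldehyde, (3R)-3-[(1S,4S,5R)-5-[tert-butyl(dimethyl)silyl]oxy-4-methyl-2-oxocyclohexyl]butanal | O=C1C[C@H](C)[C@H](O[Si](C)(C)C(C)(C)C)C[C@H]1[C@H](C)CC=O
F6 | step 6 | keto acid, (3R)-3-[(1S,4S,5R)-5-[tert-butyl(dimethyl)silyl]oxy-4-methyl-2-oxocyclohexyl]butanoic acid | O=C1C[C@H](C)[C@H](O[Si](C)(C)C(C)(C)C)C[C@H]1[C@H](C)CC(=O)O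
F7 | step 12 | carboxylic acid corresponding to ester 21 | C=C1C=C2[C@@H](CC1)[C@H](C)[C@H](O[Si](C)(C)C(C)(C)C)C[C@H]2[C@H](C)CC(=O)O
F8 | step 12 | imide, the N-acyl (R)-4-benzyl-1,3-oxazolidin-2-one of F7 | C=C1C=C2[C@@H](CC1)[C@H](C)[C@H](O[Si](C)(C)C(C)(C)C)C[C@H]2[C@H](C)CC(=O)N1[C@H](Cc3ccccc3)COC1=O
F9 | step 12 | hydroxy imide, the 12R α-hydroxy derivative of F8 | C=C1C=C2[C@@H](CC1)[C@H](C)[C@H](O[Si](C)(C)C(C)(C)C)C[C@H]2[C@H](C)[C@@H](O)C(=O)N1[C@H](Cc3ccccc3)COC1=O
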